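I started from 0.950, the charge ratio: c(reagent in the second phase) over c(substrate), both charged per volume of the first phase, for Wednesday's flask.

- Wednesday's: substrate 1 mM; reagent in the second phase 0.95 mM; the very flask that is asked about, followed so far
- flask: substrate 1.0 mM; reagent in the second phase 0.950 mM; time 5.0 min; volume of the second phase over the first 1.0

Wednesday's run (percent of the substrate charged): time / s: product / % = 10.0: 43; 20.0: 67; 30.0: 76; 50.0: 84; 80.0: 92; 90.0: 92; 120: 95

(standard deviation of a reading: 2 percentage points)

- in the second phase: reagent in the second phase; everything else is in the first
- charges count per volume of the first phase; a concentration in a rate is the amount of a species over the volume of its own phase; every rate counts per litre of the first phase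
- the numbers in the tables scatter by 2 percentage points (one standard deviation)
- steps thought possible: reagent in the reaction phase <-> reagent in the second phase; substrate + reagent in the reaction phase -> product; reagent in the reaction phase <-> dormant form
- the earlier runs hold the two phases in the same ratio of volumes as the flask asked about

- south: doubling the transfer coefficient of the reagent in the second phase, all else as stated
- north: doubling the amount of reagent in the second phase, all else as stated

- amount of product at 5.0 min, in percent of the substrate charged
- the change that raises the amount of product at 5.0 min, in percent of the substrate charged most ("none" if none brings more than 2 percentage points) (south / north / none)
- amount of product at 5.0 min, in percent of the substrate charged, after south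

The product step takes one substrate and one reagent in the reaction phase, so a ratio below one is the highest fraction of substrate that the listed steps can turn into product. Here the ratio stood below one, which made the reagent the limiting reagent and put the ceiling at 95.0 %.

But a ratio gives a height and no time, so I tested it on Wednesday's readings. The gap below the ceiling was 11 percentage points at 50.0 s and 3 points at 80.0 s, and the last reading was 95 % at 120 s, with a scatter of 2 points. The asked time was 2.50 times the time of that last reading, so I committed to just under the ceiling.

South left the ratio unchanged, so I expected less than 2 points from it. North raised the ratio to 1.90, which lifted the ceiling to the whole substrate charge, a gain of about 5 points.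

The forecast gave 94.7 %, north as the best change and 95 % after south, holding that “the reagent should be consumed fully”.

The flask gave 94.3 %, which is 99.3 % of the ratio's ceiling, and 5.7 % of its substrate remained at 5.00 min. North gained 5.7 points and south 0.045 points, leaving 94.4 % after south.

    reagent in the reaction phase ⇌ reagent in the second phase, rate k1*([reagent in the reaction phase] - [reagent in the second phase]/K1) per volume of the first phase (partition coefficient = 0.440, kL = 0.0620 s⁻¹)
    substrate + reagent in the reaction phase → product (k = 300 L mol⁻¹ s⁻¹)
    reagent in the reaction phase ⇌ dormant form (K = 0.470, k = 0.0260 s⁻¹)

With 2.5 mM of substrate, the neighbouring flask had a ratio of 0.380, so I expected a ceiling of 38.0 %. It gave 38.0 %, with 62 % of its substrate remaining.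

(The runs were generated by integration from invented constants, noise included.)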